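**Retrosynthetic overview**
1. Feature: numbered like naphthalene (C1 propenyl, C2 acyl, C4 and C7 methyl), ring A is a cyclohexa-1,3-diene (C1=C2–C3=C4) whose only sp3 atoms are the fusion carbons C4a and C8a. It is therefore a 4a,8a-dihydrobenzene with carbonyl-derived carbons on the neighbouring atoms C1 and C2, a reduced phthalic-type arene.
2. Late disconnections: C2–C(=O)–pyridone (3-lithiopyridine plus C2 aldehyde, oxidation, PMB removal) and C1–propenyl (ethylidenation of the C1 carbonyl).
3. Key disconnection C8–C8a: a samarium ketyl at C8 of a γ-aryl aldehyde adds to the free ortho carbon C8a of the benzoate ring. Ring A is bought as the arene, ring B is closed on it with loss of aromaticity, and the pyridine ring is bought.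
4. Acceptor design: C1 carries the methyl ester and the C2 carbonyl is masked as a dimethyl acetal (a phthalaldehydate). An ester para to the tether would draw the ketyl to the ipso carbon C4a and would later acidify H-8a. The C8 oxygen then lactonises onto C1, and this temporary third ring fixes the trans C4a–H during base-mediated diene conjugation. The lactone is later opened (lactol, olefination) and C8–O is removed by Barton–McCombie reduction.
5. Precursor: methyl 2-bromo-4-methylbenzoate has C1 and C2 distinct from the start. It is iodinated at C4a, joined by B-alkyl Suzuki coupling to the Roche-ester-derived 2-methylbut-3-enyl silyl ether (source of C5–C8 and of the C7 stereocentre), formylated at C2 and oxidised at C8.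

Key step: step 9

Remark: the naphthalene-type numbering of the target decalin is used for all intermediates, including the arene (C1–C4, C4a, C8a) and its side chain (C5–C8). Lactol 17 and carbinol 29 are carried as epimer mixtures at centres that are lost again.

Step 1
Reactants: 1 methyl (R)-3-hydroxy-2-methylpropanoate
Product: 2 methyl (R)-3-[(tert-butyldimethylsilyl)oxy]-2-methylpropanoate
Conditions: TBSCl, imidazole, CH2Cl2, 0 °C to rt
Reagents that add atoms: tert-butyldimethylsilyl chloride, CC(C)(C)[Si](C)(C)Cl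
Why: Standard imidazole-promoted silylation of the primary alcohol, which leaves the stereocentre (the later C7) untouched.

Step 2
Reactants: 2 methyl (R)-3-[(tert-butyldimethylsilyl)oxy]-2-methylpropanoate
Product: 3 (R)-3-[(tert-butyldimethylsilyl)oxy]-2-methylpropanal
Conditions: DIBAL-H (1.05 equiv), CH2Cl2, −78 °C; Rochelle salt
Reagents that add atoms: none
Why: Partial reduction of the ester with one equivalent of DIBAL-H at −78 °C stops at the tetrahedral aluminium acetal, so the aldehyde is released only on work-up and should keep its α-configuration if used at once.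

Step 3
Reactants: 3 (R)-3-[(tert-butyldimethylsilyl)oxy]-2-methylpropanal
Product: 4 (S)-tert-butyldimethyl[(2-methylbut-3-en-1-yl)oxy]silane
Conditions: Ph3PCH3Br, KOt-Bu, THF, 0 °C; then 3, −78 °C to 0 °C
Reagents that add atoms: methyltriphenylphosphonium bromide, C[P+](c1ccccc1)(c1ccccc1)c1ccccc1.[Br-]
Why: Wittig methylenation with the non-stabilised ylide is fast at low temperature, so the α-stereocentre should survive; the descriptor changes to S only because the priorities change.

Step 4
Reactants: 5 methyl 2-bromo-4-methylbenzoate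
Product: 6 methyl 2-bromo-5-iodo-4-methylbenzoate
Conditions: NIS, TfOH (cat.), CH2Cl2, 0 °C to rt
Reagents that add atoms: N-iodosuccinimide, O=C1CCC(=O)N1I
Why: Electrophilic aromatic iodination in which the ring position that becomes C4a is ortho to the methyl, para to bromine and meta to the ester, while the only other position with this activation is wedged between Br and CH3, so one regioisomer is expected and the later C1 and C2 carbons are told apart from the outset.

Step 5
Reactants: 4 (S)-tert-butyldimethyl[(2-methylbut-3-en-1-yl)oxy]silane; 6 methyl 2-bromo-5-iodo-4-methylbenzoate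
Product: 8 methyl 2-bromo-5-{(3S)-4-[(tert-butyldimethylsilyl)oxy]-3-methylbutyl}-4-methylbenzoate, via B-alkyl-9-BBN borane 7 (not isolated)
Conditions: 9-BBN, THF, rt; then 6, Pd(dppf)Cl2 (cat.), AsPh3 (cat.), Cs2CO3, DMF/H2O, rt
Reagents that add atoms: none
Why: Anti-Markovnikov hydroboration followed by B-alkyl Suzuki–Miyaura coupling, in which oxidative addition into C–I is much faster than into C–Br at room temperature, so the bromide is kept for C2 and the stereocentre is not touched.

Step 6
Reactants: 8 methyl 2-bromo-5-{(3S)-4-[(tert-butyldimethylsilyl)oxy]-3-methylbutyl}-4-methylbenzoate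
Product: 10 methyl 5-{(3S)-4-[(tert-butyldimethylsilyl)oxy]-3-methylbutyl}-2-formyl-4-methylbenzoate, via arylmagnesium chloride 9 (not isolated)
Conditions: i-PrMgCl·LiCl, THF, −20 °C; DMF, −20 °C to rt; H2O
Reagents that add atoms: N,N-dimethylformamide, CN(C)C=O
Why: Bromine–magnesium exchange with the turbo-Grignard reagent is accelerated by the ortho ester and tolerated by it at low temperature, and trapping with DMF is the Bouveault formylation.

Step 7
Reactants: 10 methyl 5-{(3S)-4-[(tert-butyldimethylsilyl)oxy]-3-methylbutyl}-2-formyl-4-methylbenzoate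
Product: 12 methyl 2-(dimethoxymethyl)-5-[(3S)-4-hydroxy-3-methylbutyl]-4-methylbenzoate, via silyl ether acetal 11 (not isolated)
Conditions: HC(OMe)3, CSA (cat.), MeOH, rt; Et3N quench
Reagents that add atoms: trimethyl orthoformate, COC(OC)OC; methanol, CO
Why: Acid-catalysed acetalisation with orthoformate as water scavenger, and the same acidic methanol then cleaves the primary TBS ether, so masking of the C2 carbonyl and release of the C8 alcohol are one operation.

Step 8
Reactants: 12 methyl 2-(dimethoxymethyl)-5-[(3S)-4-hydroxy-3-methylbutyl]-4-methylbenzoate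
Product: 13 methyl 2-(dimethoxymethyl)-4-methyl-5-[(3S)-3-methyl-4-oxobutyl]benzoate
Conditions: TPAP (cat.), NMO, 4 Å MS, CH2Cl2, rt
Reagents that add atoms: none
Why: The Ley–Griffith oxidation is neutral, so the acetal survives and the α-stereocentre C7 should not epimerise.

Step 9
Reactants: 13 methyl 2-(dimethoxymethyl)-4-methyl-5-[(3S)-3-methyl-4-oxobutyl]benzoate
Product: 14 methyl (7S,8R,8aS)-2-(dimethoxymethyl)-8-hydroxy-4,7-dimethyl-3,5,6,7,8,8a-hexahydronaphthalene-1-carboxylate
Conditions: SmI2 (2.4 equiv, slow addition), HMPA (12 equiv), t-BuOH (2 equiv), THF (0.01 M), 0 °C to rt; aq NaHCO3/Rochelle salt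
Reagents that add atoms: none
Why: SmI2–HMPA reduces the aldehyde to a ketyl radical at C8 that adds to the unsubstituted ring carbon C8a, ortho to the side chain and to the C1 ester, and the cyclohexadienyl radical (spin on C1, C3 and C4a) is reduced by a second SmI2 to the C1 ester dienolate and protonated by t-BuOH at C3, so ring A stays a skipped C1=C2/C4=C4a diene. The closest known reaction type is the SmI2/HMPA dearomatising ketyl–arene cyclisation of γ-aryl ketones to hexahydronaphthalenols. Ring B closes as a six-membered ring by ortho attack, formally 6-exo-trig on the C8a=C1 bond of the Kekulé structure. In the chair-like transition state the C7 methyl and the bulky samarium-bound oxygen are equatorial and C1 stays in the old ring plane, so H-8a becomes axial and cis to H-7 (8aS) and the C8 oxygen equatorial next to the ester (8R). The step needs attack at C8a rather than at C4a (5-exo, spiro) or C4: C4 is shielded by its methyl group, and ipso attack, the known course when an ester stands para to the tether, gains no ester stabilisation here because C2 carries only an acetal and the single ester is meta to C4a. Slow addition at high dilution holds back pinacol coupling and simple reduction, and any 14 that already lactonises to 15 in the flask is carried along because step 10 takes both to 16.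

Step 10
Reactants: 14 methyl (7S,8R,8aS)-2-(dimethoxymethyl)-8-hydroxy-4,7-dimethyl-3,5,6,7,8,8a-hexahydronaphthalene-1-carboxylate
Product: 16 (4aS,7S,8R,8aS)-2-(dimethoxymethyl)-4,7-dimethyl-4a,5,6,7,8,8a-hexahydronaphthalene-1,8-carbolactone (C1=C2–C3=C4 and H-4a trans to H-8a), via skipped-diene lactone 15 (not isolated)
Conditions: DBU, 4 Å MS, degassed toluene, 70 °C, Ar
Reagents that add atoms: none
Why: DBU closes the equatorial C8 hydroxyl onto the neighbouring C1 ester (lactonisation, methanol taken up by the sieves) and removes the doubly allylic γ-proton at C3, and reversible reprotonation of the C1–C3–C4a dienolate (base-mediated conjugation of a skipped dienoate) should drain to the linearly conjugated dienoate with the new C4a–H trans to H-8a, because the peri-lactone holds C8 pseudo-equatorial on ring A and C1 equatorial on the ring-B chair, so H-8a is axial to both rings and only a trans fusion avoids a twist-boat ring B.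

Step 11
Reactants: 16 (4aS,7S,8R,8aS)-2-(dimethoxymethyl)-4,7-dimethyl-4a,5,6,7,8,8a-hexahydronaphthalene-1,8-carbolactone
Product: 17 the corresponding lactol (C1–CH(OH)–O–C8, anomeric mixture, in equilibrium with the 8-hydroxy-1-carbaldehyde)
Conditions: DIBAL-H (1.1 equiv), CH2Cl2, −78 °C; Rochelle salt
Reagents that add atoms: none
Why: Partial reduction of a lactone with one equivalent of DIBAL-H at −78 °C stops at the aluminium hemiacetal, and neither the acetal nor the diene is touched.

Step 12
Reactants: 17 lactol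
Product: 18 (4aS,7S,8R,8aS)-2-(dimethoxymethyl)-4,7-dimethyl-1-[(E)-prop-1-en-1-yl]-4a,5,6,7,8,8a-hexahydronaphthalen-8-ol
Conditions: CrCl2 (8 equiv), CH3CHI2 (3 equiv), THF, rt
Reagents that add atoms: 1,1-diiodoethane, CC(I)I
Why: Takai–Utimoto ethylidenation with the gem-dichromium reagent acts on the hydroxy-dienal tautomer of the lactol, is E-selective, and being non-basic leaves the ε-acidic H-4a untouched while it frees the C8 hydroxyl.

Step 13
Reactants: 18 (4aS,7S,8R,8aS)-2-(dimethoxymethyl)-4,7-dimethyl-1-[(E)-prop-1-en-1-yl]-4a,5,6,7,8,8a-hexahydronaphthalen-8-ol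
Product: 20 O-(C8) S-methyl dithiocarbonate (xanthate) of 18, via sodium xanthate 19 (not isolated)
Conditions: NaH, THF, 0 °C; CS2; MeI, 0 °C to rt
Reagents that add atoms: carbon disulfide, S=C=S; iodomethane, CI
Why: Standard xanthate formation, the least sterically demanding thiocarbonylation for the flanked secondary alcohol, and safe here because 18 has no other acidic site once C1 is no longer a carbonyl carbon.

Step 14
Reactants: 20 xanthate of 18
Product: 21 (4aS,7S,8aS)-2-(dimethoxymethyl)-4,7-dimethyl-1-[(E)-prop-1-en-1-yl]-4a,5,6,7,8,8a-hexahydronaphthalene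
Conditions: Bu3SnH (0.4 M), Et3B/air (cat.), toluene, rt
Reagents that add atoms: none
Why: Barton–McCombie deoxygenation in which the secondary C8 radical is quenched by concentrated Bu3SnH faster than it can engage the neighbouring π system (3-exo and 5-endo closures are geometrically poor in the rigid peri arrangement), while room-temperature initiation keeps the reversible stannyl addition to the triene unproductive.

Step 15
Reactants: 21 (4aS,7S,8aS)-2-(dimethoxymethyl)-4,7-dimethyl-1-[(E)-prop-1-en-1-yl]-4a,5,6,7,8,8a-hexahydronaphthalene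
Product: 22 (4aS,7S,8aS)-4,7-dimethyl-1-[(E)-prop-1-en-1-yl]-4a,5,6,7,8,8a-hexahydronaphthalene-2-carbaldehyde
Conditions: PPTS (cat.), acetone/H2O, rt
Reagents that add atoms: water, O
Why: Hydrolysis of an allylic dimethyl acetal runs through a conjugated oxocarbenium ion and therefore needs only very mild acid, which should spare the triene and the now γ-acidic H-8a.

Step 16
Reactants: 23 pyridine-2,4-diol (4-hydroxy-2-pyridone)
Product: 24 3,5-dibromopyridine-2,4-diol
Conditions: NBS (2.1 equiv), MeCN, 0 °C to rt
Reagents that add atoms: N-bromosuccinimide, O=C1CCC(=O)N1Br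
Why: Electrophilic bromination of the electron-rich 4-hydroxy-2-pyridone takes place at the two positions activated by the oxygen functions, C3 and C5, and exhaustive bromination avoids any regiochemical question.

Step 17
Reactants: 24 3,5-dibromopyridine-2,4-diol
Product: 25 3,5-dibromo-2,4-bis[(4-methoxybenzyl)oxy]pyridine
Conditions: PMBCl, Ag2CO3, toluene, 60 °C, dark
Reagents that add atoms: 4-methoxybenzyl chloride, COc1ccc(CCl)cc1
Why: Silver-salt alkylation in a non-polar solvent directs the benzylic halide to oxygen rather than to nitrogen of the pyridone, giving the 2,4-dialkoxypyridine needed for later metalation.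

Step 18
Reactants: 25 3,5-dibromo-2,4-bis[(4-methoxybenzyl)oxy]pyridine; 26 {4-[(4-methoxybenzyl)oxy]phenyl}boronic acid
Product: 27 3-bromo-2,4-bis[(4-methoxybenzyl)oxy]-5-{4-[(4-methoxybenzyl)oxy]phenyl}pyridine
Conditions: Pd(PPh3)4 (cat.), Na2CO3, DME/H2O, 70 °C
Reagents that add atoms: none
Why: Site-selective Suzuki–Miyaura coupling in which oxidative addition should prefer the C5 bromide, which has only one ortho substituent and sits at the less electron-rich position, over the C3 bromide buried between two benzyloxy groups.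

Step 19
Reactants: 27 3-bromo-2,4-bis[(4-methoxybenzyl)oxy]-5-{4-[(4-methoxybenzyl)oxy]phenyl}pyridine; 22 (4aS,7S,8aS)-4,7-dimethyl-1-[(E)-prop-1-en-1-yl]-4a,5,6,7,8,8a-hexahydronaphthalene-2-carbaldehyde
Product: 29 (pyridin-3-yl)(hexahydronaphthalen-2-yl)methanol from 27 and 22 (epimer mixture at the carbinol carbon), via 3-lithiopyridine 28 (not isolated)
Conditions: n-BuLi, THF, −78 °C; then 22, −78 °C; H2O
Reagents that add atoms: none
Why: Bromine–lithium exchange at −78 °C gives the 3-lithiopyridine flanked by two alkoxy groups, which adds 1,2 to the enal faster than it deprotonates it; the new carbinol centre is of no consequence because it is oxidised next.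

Step 20
Reactants: 29 carbinol
Product: 30 tris-PMB-protected ilicicolin J (C2 aryl ketone)
Conditions: Dess–Martin periodinane, NaHCO3, CH2Cl2, 0 °C to rt
Reagents that add atoms: none
Why: Dess–Martin oxidation under bicarbonate buffer converts the doubly activated carbinol into the ketone without acid, strong base or a dehydrogenating oxidant that could ionise it, epimerise C8a or aromatise ring A.

Step 21
Reactants: 30 tris-PMB-protected ilicicolin J
Product: 31 ilicicolin J
Conditions: TFA, anisole, CH2Cl2, 0 °C
Reagents that add atoms: none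
Why: Acidolysis of the three 4-methoxybenzyl ethers with anisole as cation trap is fast at 0 °C, and the liberated 2-hydroxypyridine tautomerises to the 4-hydroxy-2-pyridone of the target.

**Compound list**
1 | methyl (R)-3-hydroxy-2-methylpropanoate | COC(=O)[C@H](C)CO | starting material
2 | methyl (R)-3-[(tert-butyldimethylsilyl)oxy]-2-methylpropanoate | COC(=O)[C@H](C)CO[Si](C)(C)C(C)(C)C | intermediate
3 | (R)-3-[(tert-butyldimethylsilyl)oxy]-2-methylpropanal | O=C[C@H](C)CO[Si](C)(C)C(C)(C)C | intermediate
4 | (S)-tert-butyldimethyl[(2-methylbut-3-en-1-yl)oxy]silane | C=C[C@H](C)CO[Si](C)(C)C(C)(C)C | intermediate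
5 | methyl 2-bromo-4-methylbenzoate | COC(=O)c1ccc(C)cc1Br | starting material
6 | methyl 2-bromo-5-iodo-4-methylbenzoate | COC(=O)c1cc(I)c(C)cc1Br | intermediate
7 | 9-{(3S)-4-[(tert-butyldimethylsilyl)oxy]-3-methylbutyl}-9-borabicyclo[3.3.1]nonane | B1(CC[C@H](C)CO[Si](C)(C)C(C)(C)C)C2CCCC1CCC2 | intermediate
8 | methyl 2-bromo-5-{(3S)-4-[(tert-butyldimethylsilyl)oxy]-3-methylbutyl}-4-methylbenzoate | COC(=O)c1cc(CC[C@H](C)CO[Si](C)(C)C(C)(C)C)c(C)cc1Br | intermediate
9 | arylmagnesium chloride from 8 (Mg at C2) | COC(=O)c1cc(CC[C@H](C)CO[Si](C)(C)C(C)(C)C)c(C)cc1[Mg]Cl | intermediate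
10 | methyl 5-{(3S)-4-[(tert-butyldimethylsilyl)oxy]-3-methylbutyl}-2-formyl-4-methylbenzoate | COC(=O)c1cc(CC[C@H](C)CO[Si](C)(C)C(C)(C)C)c(C)cc1C=O | intermediate
11 | methyl 5-{(3S)-4-[(tert-butyldimethylsilyl)oxy]-3-methylbutyl}-2-(dimethoxymethyl)-4-methylbenzoate | COC(=O)c1cc(CC[C@H](C)CO[Si](C)(C)C(C)(C)C)c(C)cc1C(OC)OC | intermediate
12 | methyl 2-(dimethoxymethyl)-5-[(3S)-4-hydroxy-3-methylbutyl]-4-methylbenzoate | COC(=O)c1cc(CC[C@H](C)CO)c(C)cc1C(OC)OC | intermediate
13 | methyl 2-(dimethoxymethyl)-4-methyl-5-[(3S)-3-methyl-4-oxobutyl]benzoate | COC(=O)c1cc(CC[C@H](C)C=O)c(C)cc1C(OC)OC | intermediate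
14 | methyl (7S,8R,8aS)-2-(dimethoxymethyl)-8-hydroxy-4,7-dimethyl-3,5,6,7,8,8a-hexahydronaphthalene-1-carboxylate | COC(=O)C1=C(C(OC)OC)CC(C)=C2CC[C@H](C)[C@@H](O)[C@H]12 | intermediate
15 | (7S,8R,8aS)-2-(dimethoxymethyl)-4,7-dimethyl-3,5,6,7,8,8a-hexahydronaphthalene-1,8-carbolactone (C1=C2, C4=C4a) | O=C1O[C@@H]2[C@@H](C)CCC3=C(C)CC(C(OC)OC)=C1[C@@H]23 | intermediate
16 | (4aS,7S,8R,8aS)-2-(dimethoxymethyl)-4,7-dimethyl-4a,5,6,7,8,8a-hexahydronaphthalene-1,8-carbolactone (C1=C2–C3=C4, trans-fused) | O=C1O[C@@H]2[C@@H](C)CC[C@@H]3C(C)=CC(C(OC)OC)=C1[C@@H]23 | intermediate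
17 | lactol of 16 (anomeric mixture) | OC1O[C@@H]2[C@@H](C)CC[C@@H]3C(C)=CC(C(OC)OC)=C1[C@@H]23 | intermediate
18 | (4aS,7S,8R,8aS)-2-(dimethoxymethyl)-4,7-dimethyl-1-[(E)-prop-1-en-1-yl]-4a,5,6,7,8,8a-hexahydronaphthalen-8-ol | C/C=C/C1=C(C(OC)OC)C=C(C)[C@H]2CC[C@H](C)[C@@H](O)[C@H]12 | intermediate
19 | sodium O-(C8) dithiocarbonate of 18 | C/C=C/C1=C(C(OC)OC)C=C(C)[C@H]2CC[C@H](C)[C@@H](OC(=S)[S-])[C@H]12.[Na+] | intermediate
20 | O-(C8) S-methyl dithiocarbonate of 18 | C/C=C/C1=C(C(OC)OC)C=C(C)[C@H]2CC[C@H](C)[C@@H](OC(=S)SC)[C@H]12 | intermediate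
21 | (4aS,7S,8aS)-2-(dimethoxymethyl)-4,7-dimethyl-1-[(E)-prop-1-en-1-yl]-4a,5,6,7,8,8a-hexahydronaphthalene | C/C=C/C1=C(C(OC)OC)C=C(C)[C@H]2CC[C@H](C)C[C@H]12 | intermediate
22 | (4aS,7S,8aS)-4,7-dimethyl-1-[(E)-prop-1-en-1-yl]-4a,5,6,7,8,8a-hexahydronaphthalene-2-carbaldehyde | C/C=C/C1=C(C=O)C=C(C)[C@H]2CC[C@H](C)C[C@H]12 | intermediate
23 | pyridine-2,4-diol | Oc1ccnc(O)c1 | starting material
24 | 3,5-dibromopyridine-2,4-diol | Oc1ncc(Br)c(O)c1Br | intermediate
25 | 3,5-dibromo-2,4-bis[(4-methoxybenzyl)oxy]pyridine | COc1ccc(COc2ncc(Br)c(OCc3ccc(OC)cc3)c2Br)cc1 | intermediate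
26 | {4-[(4-methoxybenzyl)oxy]phenyl}boronic acid | COc1ccc(COc2ccc(B(O)O)cc2)cc1 | starting material
27 | 3-bromo-2,4-bis[(4-methoxybenzyl)oxy]-5-{4-[(4-methoxybenzyl)oxy]phenyl}pyridine | COc1ccc(COc2ccc(-c3cnc(OCc4ccc(OC)cc4)c(Br)c3OCc3ccc(OC)cc3)cc2)cc1 | intermediate
28 | 3-lithio analogue of 27 | COc1ccc(COc2ccc(-c3cnc(OCc4ccc(OC)cc4)c([Li])c3OCc3ccc(OC)cc3)cc2)cc1 | intermediate
29 | carbinol from 28 and 22 (epimer mixture at the carbinol carbon) | C/C=C/C1=C(C(O)c2c(OCc3ccc(OC)cc3)ncc(-c3ccc(OCc4ccc(OC)cc4)cc3)c2OCc2ccc(OC)cc2)C=C(C)[C@H]2CC[C@H](C)C[C@H]12 | intermediate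
30 | tris-PMB-protected ilicicolin J | C/C=C/C1=C(C(=O)c2c(OCc3ccc(OC)cc3)ncc(-c3ccc(OCc4ccc(OC)cc4)cc3)c2OCc2ccc(OC)cc2)C=C(C)[C@H]2CC[C@H](C)C[C@H]12 | intermediate
31 | ilicicolin J | C/C=C/C1=C(C(=O)c2c(O)c(-c3ccc(O)cc3)c[nH]c2=O)C=C(C)[C@H]2CC[C@H](C)C[C@H]12 | target

**Step count**
- Total steps: 21.
- Longest linear sequence: 17 steps (steps 1–3, 5–15, 19–21).

**Steps most likely to fail**

**Step 9.** The aldehyde ketyl may be lost to pinacol coupling or to further reduction back to alcohol 12 before it reaches the ring. It may also attack the methyl-bearing carbon C4, para to the ester.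
- The fallback raises the radical affinity of the ring with a removable π-bound metal instead of relying on the ester alone.
- It sets out from 12. Heating with Cr(CO)6 in Bu2O/THF gives the tricarbonylchromium complex of alcohol 12 F1 as two planar-chiral diastereomers, which are separated. The one whose free face matches the chair with equatorial C7 methyl is used.
- Parikh–Doering oxidation gives the tricarbonylchromium complex of aldehyde 13 F2.
- SmI2/HMPA/t-BuOH then closes C8–C8a by the known ketyl addition to η6-arene tricarbonylchromium complexes, in which the radical enters anti to chromium.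
- Protonation and decomplexation in air and light release 14, where the route is rejoined.

**Step 10.** Reprotonation of the dienolate may stop at C1 (deconjugated diene). Traces of oxygen may aromatise ring A. Lactonisation may lag, so that C4a is protonated without the tether and facial control is lost.
- The fallback delivers H-4a as a palladium-bound hydride instead of a proton.
- It sets out from 14. Hydroxyl-directed epoxidation (VO(acac)2, t-BuOOH) of the electron-rich C4=C4a bond on the face of the C8 hydroxyl gives the 4,4a-epoxy hydroxy ester F3.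
- DBU opens the epoxide by γ-deprotonation at C3 (E1cB) and lactonises, giving the 4a-hydroxy dienyl lactone F4.
- LiHMDS and ClCO2Me give the tertiary allylic methyl carbonate F5.
- Pd2(dba)3/PBu3 with HCO2H/Et3N (Tsuji formate hydrogenolysis) ionises anti to the leaving group. It transfers hydride from palladium to the more substituted allyl terminus C4a, on the face opposite to the departed oxygen and therefore trans to H-8a. This gives 16.

**Step 14.** The stannyl radical may add to the conjugated triene (hydrostannation, E/Z scrambling of the propenyl group). The C8 radical may be diverted by hydrogen transfer from allylic positions.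
- The fallback removes the C8 oxygen before the propenyl group exists.
- It sets out from 16. Excess DIBAL-H gives the 1-hydroxymethyl-8-ol diol F6.
- TBSCl/imidazole silylates only the primary allylic alcohol, giving the mono-TBS ether F7.
- NaH, CS2 and MeI give the C8 xanthate F8.
- Bu3SnH/AIBN gives the 8-deoxy silyl ether F9.
- TBAF gives the allylic alcohol F10, and MnO2 gives the 1-carbaldehyde F11.
- Takai–Utimoto ethylidenation of this free aldehyde gives 21.

**Further compounds**
F1 | step 9 | tricarbonyl(η6-arene)chromium complex of alcohol 12 | COC(=O)c1cc(CC[C@H](C)CO)c(C)cc1C(OC)OC.[Cr].[C-]#[O+].[C-]#[O+].[C-]#[O+]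
F2 | step 9 | tricarbonyl(η6-arene)chromium complex of aldehyde 13 | COC(=O)c1cc(CC[C@H](C)C=O)c(C)cc1C(OC)OC.[Cr].[C-]#[O+].[C-]#[O+].[C-]#[O+]
F3 | step 10 | 4,4a-epoxide of 14 (oxygen on the face of the C8 hydroxyl and H-8a) | COC(=O)C1=C(C(OC)OC)C[C@@]2(C)O[C@]23CC[C@H](C)[C@@H](O)[C@H]13
F4 | step 10 | 4a-hydroxy analogue of lactone 16 (4a-OH cis to H-8a) | O=C1O[C@@H]2[C@@H](C)CC[C@@]3(O)C(C)=CC(C(OC)OC)=C1[C@@H]23
F5 | step 10 | 4a-O-methoxycarbonyl derivative of F4 | O=C1O[C@@H]2[C@@H](C)CC[C@@]3(OC(=O)OC)C(C)=CC(C(OC)OC)=C1[C@@H]23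
F6 | step 14 | (4aS,7S,8R,8aS)-2-(dimethoxymethyl)-1-(hydroxymethyl)-4,7-dimethyl-4a,5,6,7,8,8a-hexahydronaphthalen-8-ol | OCC1=C(C(OC)OC)C=C(C)[C@H]2CC[C@H](C)[C@@H](O)[C@H]12
F7 | step 14 | primary TBS ether of F6 | CC(C)(C)[Si](C)(C)OCC1=C(C(OC)OC)C=C(C)[C@H]2CC[C@H](C)[C@@H](O)[C@H]12
F8 | step 14 | C8 S-methyl xanthate of F7 | CC(C)(C)[Si](C)(C)OCC1=C(C(OC)OC)C=C(C)[C@H]2CC[C@H](C)[C@@H](OC(=S)SC)[C@H]12
F9 | step 14 | 8-deoxy TBS ether | CC(C)(C)[Si](C)(C)OCC1=C(C(OC)OC)C=C(C)[C@H]2CC[C@H](C)C[C@H]12
F10 | step 14 | [(4aS,7S,8aS)-2-(dimethoxymethyl)-4,7-dimethyl-4a,5,6,7,8,8a-hexahydronaphthalen-1-yl]methanol | OCC1=C(C(OC)OC)C=C(C)[C@H]2CC[C@H](C)C[C@H]12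
F11 | step 14 | (4aS,7S,8aS)-2-(dimethoxymethyl)-4,7-dimethyl-4a,5,6,7,8,8a-hexahydronaphthalene-1-carbaldehyde | O=CC1=C(C(OC)OC)C=C(C)[C@H]2CC[C@H](C)C[C@H]12
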